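# Design of a total synthesis of β-collatolic acid (34)

## The problem

β-Collatolic acid (34) is an achiral diaryl ether. Ring A is a pentasubstituted β-resorcylic acid: C1 carries the carboxyl group, C2 the 2-oxoheptyl chain, C3 the ether oxygen, C4 and C6 the hydroxyls, and C5 the only hydrogen. Ring B is a 6-methoxy-3-pentylisocoumarin bound through the oxygen on its C8. The ether joins two carbons that are each flanked on both sides (ring A C3 between the side chain and the C4 oxygen, ring B C8 beside C8a with its lactone carbonyl), so a late aryl–oxygen coupling would be the most hindered bond formation of the whole synthesis. There are no stereocenters, so every selectivity question is one of regio- or chemoselectivity. Both rings hold the same unit, a carboxyl group ortho to a CH2–CO–pentyl chain, closed to the enol lactone in ring B and open in ring A. Any acidic or dehydrating treatment that closes one can close the other, so the two must be kept apart by protection until the end. The groups that will not stand rough treatment are: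

- the isocoumarin, which hydroxide and alkoxide open and which can be reduced at C3–C4;
- the free resorcylic acid, prone to decarboxylation and oxidation;
- the ring A keto acid, which forms a lactol or a second isocoumarin under acid;
- along the way, a benzyl ester facing organolithium reagents.

The feature that opens the key step is the substitution of ring B: oxygen on C6 and C8, C7–H between them, C5–H, and carbon substituents on C8a and C4a. A vinylketene and an alkoxyalkyne give exactly this pattern. The alkyne supplies C7–H and C8 with its oxygen (already bonded to ring A), the ketene carbonyl becomes C6–OH, the substituted ketene carbon becomes C8a with the future lactone carbonyl, and the alkenyl group gives C4a, C5 and a methyl that becomes C4.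

## Retrosynthesis

**34 to 33 and 32 (three O–benzyl bonds, then the dioxolane).** The last steps are settled first because they fix every protecting group. The acid and both phenols of ring A are released together by hydrogenolysis of tribenzyl compound 33. These are neutral conditions, so the keto acid never meets acid or base that could close ring A to a second isocoumarin. One step earlier the ring A ketone is freed from dioxolane 32 by dilute aqueous acid, under which the benzyl ester cannot lactonize. An ester that needs hydroxide would open the ring B lactone, and one that needs strong acid would dehydrate ring A, so benzyl is the choice. The forward reaction must spare the C3–C4 double bond of the isocoumarin.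

**32 to 30, 29, then 27 and 3 (C1–O2 and C3–C4 of the pyranone ring).** The enol lactone is cut at its acyl–oxygen bond to keto acid 30, and the ketone at its benzylic bond to toluate 27 and Weinreb amide 3. Direct acid-catalysed closure of keto ester 29 would save a step, but it would strip the dioxolane and let ring A close as well. The closure therefore runs through acid 30 and a base-buffered anhydride activation, and the dioxolane is what tells the two keto-carboxyl units apart. The forward steps ask for lateral lithiation at the ring B methyl in the presence of ring A, and for hydrolysis of the ring B ethyl ester beside the hindered benzyl ester.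

**27 to 26 (O–CH3).** The C6 methyl ether is cut to the phenol, which is exactly what the benzannulation delivers. Nothing is asked but O-alkylation of the only free hydroxyl.

**26 to 17 and 21 (C8a–C4a, C6–C7, C8–C8a and C5–C6).** Ring B is taken apart completely into aryl ethynyl ether 17 and diazo ketoester 21. The neighbouring cut, an aryl–oxygen coupling between two finished rings, would form one bond at the most crowded site. This cut forms four bonds and the ring in one operation and never makes an aryl–oxygen bond between two rings, since the ether oxygen enters ring B already attached to ring A. The precursors are far simpler: 17 is ring A plus two carbons, and 21 is an eight-carbon acyclic compound. The forward reaction must add the ketene C=C to the alkyne with the right orientation and must not be diverted through the ester carbonyl.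

**21 to 18 and 19 (the bond between the diazo carbon and the carbonyl carbon).** The diazo ketoester comes from ethyl diazoacetate 18 and methacrolein 19 by aldol-type addition and oxidation. Diazo transfer to the corresponding unsaturated keto ester would start from an unstable, polymerizable compound, so the aldol route is preferred. Only 1,2-addition to the aldehyde is required.

**17 to 14, then 12 and 13 (the oxygen–alkyne bond).** The ethynyl ether is traced through dichlorovinyl ether 14 to phenol 12 and trichloroethylene 13. Here the hindered phenol oxygen meets a small two-carbon electrophile made from 13 in the flask, not a second hindered ring. The forward sequence needs two eliminations and a halogen–metal exchange that leave the benzyl ester alone.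

**12 to 9 and 8 (C3–O, through C3–I).** The phenol oxygen is introduced by iodination of 8 and conversion of iodide 9 through magnesium and boron. Oxygenation of an earlier free resorcinol would leave three hydroxyls that cannot easily be told apart, whereas iodination of the diether gives one free phenol beside two benzyl ethers. The demand is regioselective iodination at C3 and not at C5.

**8 to 7, then 5 and 3 (ketal; C–C bond of the side chain).** The dioxolane is cut to ketone 7, and 7 to toluate 5 and Weinreb amide 3. The methyl group of 5 is the nucleophile, so the same amide 3 serves both rings. A resorcylic acid without the methyl group would demand C–C bond formation at the most hindered ring position; with the methyl in place the bond is made outside the ring.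

**5 to 4; 3 to 1 and 2.** Tribenzyl compound 5 comes in one step from orsellinic acid 4, which already holds the carboxyl, both oxygens and the C2 carbon. Amide 3 comes from hexanoyl chloride 1 and hydroxylamine salt 2.

## Roads not taken

**Alternative 1: Ring A by Michael–Dieckmann annulation on a finished ring B.** The cut is at ring A bonds C1–C2 and C5–C6. In the forward step the sodium enolate of dibenzyl malonate A2 adds to the β-carbon of the α-aryloxy enone A1, whose aryloxy group is the complete isocoumarin. The methyl ketone enolate then closes on a malonate ester to give cyclohexenone A3 (trans, racemic; both centres vanish on aromatization).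

- Merits: the ether C–O bond is made by displacement at an sp3 carbon of an α-halo ketone, the easiest possible answer to the crowded ether. There is no photochemistry and no ynol ether.
- Weak points: A1 is a trisubstituted enone with a donor oxygen on its α-carbon and a branched β-substituent, so it is a poor Michael acceptor. A basic malonate enolate meets the isocoumarin lactone. Above all, A3 is one oxidation level short of aromatic, and the required dehydrogenation competes with a redox-neutral aromatization by loss of the ring B phenoxide from C3. That pathway destroys the very bond the route exists to make.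
- Comparison: in forming the ether bond this road is better than the chosen plan, and it avoids the least precedented step. The chosen plan sets against it that ring B is born aromatic by tautomerization alone, and that the ether oxygen sits on sp2 carbon from the moment it is installed.

**Alternative 2: Ring A by cycloaddition of a bis(silyloxy)diene with an alkynoate.** The cut is at ring A bonds C2–C3 and C1–C6. Diene A4 (its aryloxy group again the complete isocoumarin) adds to benzyl alkynoate A5; loss of methanol and desilylation give resorcylate A6, the benzyl ester of the target with the ketone as dioxolane.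

- Merits: this is the most convergent road. A6 is two deprotections from 34, whereas the chosen plan needs six steps after its key step. The polarization of the diene gives the right regiochemistry, and the ether oxygen is again set by displacement at sp3 carbon.
- Weak points: such dienes add readily to propiolates and allenes, but A5 is a β-alkyl alkynoate with a quaternary ketal carbon one atom from the triple bond. The diene terminus that must attack carries the bulky aryloxy group. Forcing the reaction thermally invites desilylation of A4. The isocoumarin must also survive two silyl enol ether formations under strong base.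
- Comparison: if the cycloaddition worked it would beat the chosen plan on step count. The chosen plan sets against it a terminal, unhindered alkyne that meets a strongly electrophilic ketene at room temperature. It also forms the less substituted ring B (two C–H positions), leaving the hexasubstituted ring A to stepwise aromatic chemistry of known regiochemistry.

**Alternative 3: Aryne insertion into a malonate to give the ring B homophthalate.** The cut is at C4a–C4 and C8a–C1 of ring B; no ring closes. Fluoride releases the 3-aryloxy-5-methoxybenzyne from silyl triflate A7. Dimethyl malonate A8 adds with its carbon at C4a, distal to the aryloxy group, and the aryl anion at C8a takes over an ester group, giving homophthalate A9.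

- Merits: the regiochemistry, governed by the oxygen substituent next to the aryne, is the right one. The conditions are mild. C4 arrives as an activated methylene, so no lithium amide is used on the full molecule; here it is better than step 12 of the chosen plan.
- Weak points: the diaryl ether must exist before the key step, so the hindered aryl–oxygen coupling is only moved, not removed. Turning A9 into the 3-pentylisocoumarin needs C-acylation, selective ester hydrolysis and decarboxylation beside the benzyl ester and dioxolane of ring A. The key step closes no ring.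
- Comparison: the key step is milder than photolysis plus heating and probably more predictable, but step economy is poorer and the central difficulty remains. The chosen plan carries the ether oxygen into ring B on a two-carbon unit and closes the ring in the same operation.

Key step: step 10

**Remarks on the chemistry.**
- Ring A locants are those of the names below (C1 carboxyl-bearing, C2 side chain, C3 ether oxygen, C4 and C6 oxygens, C5 hydrogen); ring B has isocoumarin locants.
- Assumption: orsellinic acid (4) is taken as a purchasable fine chemical.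
- The target is treated as the open keto acid, as drawn.
- Amide 3 is made once and used in steps 3 and 12.

## Route

Step 1
Reactants: 1 hexanoyl chloride; 2 N,O-dimethylhydroxylamine hydrochloride
Product: 3 N-methoxy-N-methylhexanamide
Conditions: Et3N (2.2 equiv), CH2Cl2, 0 °C → rt
Reagents that add atoms: none
Why: N-acylation of the hydroxylamine salt by the acid chloride, the standard preparation of a Weinreb amide.

Step 2
Reactants: 4 orsellinic acid
Product: 5 benzyl 4,6-bis(benzyloxy)-2-methylbenzoate
Conditions: BnBr (3.5 equiv), K2CO3, DMF, rt → 60 °C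
Reagents that add atoms: benzyl bromide, BrCc1ccccc1
Why: Williamson O-alkylation of the carboxylate and both phenoxides; the chelated hydroxyl ortho to the ester reacts last and needs the excess and mild heating.

Step 3
Reactants: 5 benzyl 4,6-bis(benzyloxy)-2-methylbenzoate; 3 N-methoxy-N-methylhexanamide
Product: 7 benzyl 4,6-bis(benzyloxy)-2-(2-oxoheptyl)benzoate, via lithiated toluate 6 (not isolated)
Conditions: LiN(i-Pr)2 (1.3 equiv), THF, −78 °C; then 3, −78 → −40 °C; aq. NH4Cl
Reagents that add atoms: none
Why: Lateral lithiation of an ortho-toluate followed by Weinreb amide acylation, which stops at the ketone; this is the standard way to extend orsellinate ethers at the methyl group.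

Step 4
Reactants: 7 benzyl 4,6-bis(benzyloxy)-2-(2-oxoheptyl)benzoate
Product: 8 benzyl 4,6-bis(benzyloxy)-2-[(2-pentyl-1,3-dioxolan-2-yl)methyl]benzoate
Conditions: TMSOCH2CH2OTMS, TMSOTf (5 mol%), CH2Cl2, −78 → −20 °C; pyridine
Reagents that add atoms: 1,2-bis(trimethylsilyloxy)ethane, C[Si](C)(C)OCCO[Si](C)(C)C
Why: Silyl-transfer ketalization under aprotic, low-temperature conditions that are too mild for the neighbouring benzyl ester to enol-lactonize; the masked ketone later ensures that only ring B can close.

Step 5
Reactants: 8 benzyl 4,6-bis(benzyloxy)-2-[(2-pentyl-1,3-dioxolan-2-yl)methyl]benzoate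
Product: 9 benzyl 4,6-bis(benzyloxy)-3-iodo-2-[(2-pentyl-1,3-dioxolan-2-yl)methyl]benzoate
Conditions: NIS (1.05 equiv), CF3CO2H (10 mol%), MeCN, 0 °C → rt
Reagents that add atoms: N-iodosuccinimide, O=C1CCC(=O)N1I
Why: Electrophilic aromatic iodination; C3 is para to the C6 ether and ortho to the C4 ether, whereas C5 is wedged between two benzyloxy groups, which is the usual outcome for 5-alkylresorcinol diethers.

Step 6
Reactants: 9 benzyl 4,6-bis(benzyloxy)-3-iodo-2-[(2-pentyl-1,3-dioxolan-2-yl)methyl]benzoate
Product: 12 benzyl 4,6-bis(benzyloxy)-3-hydroxy-2-[(2-pentyl-1,3-dioxolan-2-yl)methyl]benzoate, via arylmagnesium chloride 10 (not isolated), via dimethyl arylboronate 11 (not isolated)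
Conditions: i-PrMgCl·LiCl, THF, −20 °C; B(OMe)3, −20 → 0 °C; then 30% H2O2, aq. NaOH, 0 °C
Reagents that add atoms: hydrogen peroxide, OO
Why: Iodine–magnesium exchange (tolerated by the hindered ester at −20 °C), borylation and oxidative aryl shift from boron to oxygen, the standard ester-compatible path from an aryl iodide to a phenol.

Step 7
Reactants: 12 benzyl 4,6-bis(benzyloxy)-3-hydroxy-2-[(2-pentyl-1,3-dioxolan-2-yl)methyl]benzoate; 13 trichloroethylene
Product: 14 benzyl 4,6-bis(benzyloxy)-3-{[(E)-1,2-dichloroethenyl]oxy}-2-[(2-pentyl-1,3-dioxolan-2-yl)methyl]benzoate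
Conditions: K2CO3, DMF, 70 °C
Reagents that add atoms: none
Why: Base-induced elimination gives dichloroacetylene in the flask and the phenoxide adds to it in anti fashion, giving the (E)-dichlorovinyl ether; the small electrophile suits a phenol flanked on both sides.

Step 8
Reactants: 14 benzyl 4,6-bis(benzyloxy)-3-{[(E)-1,2-dichloroethenyl]oxy}-2-[(2-pentyl-1,3-dioxolan-2-yl)methyl]benzoate
Product: 17 benzyl 4,6-bis(benzyloxy)-3-(ethynyloxy)-2-[(2-pentyl-1,3-dioxolan-2-yl)methyl]benzoate, via chloroethynyl ether 15 (not isolated), via lithium alkynide 16 (not isolated)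
Conditions: n-BuLi (2.2 equiv), THF, −78 °C; MeOH, −78 °C
Reagents that add atoms: none
Why: Deprotonation with loss of LiCl gives the chloroalkyne, chlorine–lithium exchange gives the lithium alkynide and methanol protonates it (the trichloroethylene route to ynol ethers). Both events are fast at −78 °C, where the twisted, doubly ortho-substituted benzyl ester should add butyllithium only slowly; 17 is used at once.

Step 9
Reactants: 18 ethyl diazoacetate; 19 methacrolein
Product: 21 ethyl 2-diazo-4-methyl-3-oxopent-4-enoate, via aldol adduct 20 (not isolated)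
Conditions: DBU (10 mol%), DMSO, rt; then IBX (1.5 equiv), rt
Reagents that add atoms: none
Why: Amine-catalysed aldol-type addition of the diazo ester to the aldehyde carbonyl, then oxidation of the allylic diazo alcohol by IBX in the same pot, a known one-pot route to 2-diazo-3-oxo esters.

Step 10
Reactants: 17 benzyl 4,6-bis(benzyloxy)-3-(ethynyloxy)-2-[(2-pentyl-1,3-dioxolan-2-yl)methyl]benzoate; 21 ethyl 2-diazo-4-methyl-3-oxopent-4-enoate
Product: 26 benzyl 4,6-bis(benzyloxy)-3-[2-(ethoxycarbonyl)-5-hydroxy-3-methylphenoxy]-2-[(2-pentyl-1,3-dioxolan-2-yl)methyl]benzoate, via vinylketene 22 (not isolated), via cyclobutenone 23 (not isolated), via dienylketene 24 (not isolated), via cyclohexadienone 25 (not isolated)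
Conditions: 21 (1.5 equiv, added slowly), hν (300–350 nm, Pyrex), ClCH2CH2Cl, rt; then 80 °C
Reagents that add atoms: none
Why: Proposed new method: irradiation of 21 expels N2 and the isopropenyl group shifts to the carbene carbon (Wolff rearrangement, C8a–C4a) to give ketene 22; the electron-rich CH terminus of ynol ether 17 attacks the ketene carbonyl carbon and the oxygen-bearing alkyne carbon closes onto the ester-bearing carbon, so [2+2] cycloaddition gives 3-aryloxycyclobutenone 23 (C6–C7 and C8–C8a). Heating opens 23 by four-electron electrocyclic reversion to dienylketene 24, and ring B closes by thermal disrotatory six-electron electrocyclization between the ketene carbon and the isopropenyl CH2 (C5–C6) to dienone 25, which tautomerizes to phenol 26. The closest known reaction type is the Danheiser benzannulation in its photochemical Wolff variant, established for alkenyl diazomethyl ketones with alkoxy- and silyloxyalkynes; new here are the ester on the ketene carbon and an aryl ethynyl ether as partner. No stereocenter is formed, since the quaternary carbon of 23 is racemic and is lost on ring opening. The step needs regioselective [2+2] addition, which the polarization of the ynol ether against the electrophilic ketene carbon secures, and it needs the ketene C=C to react in preference to [4+2] capture through the ester carbonyl; a weakly polar solvent, a low stationary ketene concentration and the lower tendency of an ester carbonyl (compared with a ketone carbonyl) to act as heterodiene terminus are relied on for that. Ring opening of 23 with the ester turned toward the ketene is reversible, so only the isomer able to cyclize drains to the phenol. The aryl ethynyl ether has no hydrogen placed for retro-ene loss of ketene and should survive the thermal stage.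

Step 11
Reactants: 26 benzyl 4,6-bis(benzyloxy)-3-[2-(ethoxycarbonyl)-5-hydroxy-3-methylphenoxy]-2-[(2-pentyl-1,3-dioxolan-2-yl)methyl]benzoate
Product: 27 benzyl 4,6-bis(benzyloxy)-3-[2-(ethoxycarbonyl)-5-methoxy-3-methylphenoxy]-2-[(2-pentyl-1,3-dioxolan-2-yl)methyl]benzoate
Conditions: MeI, K2CO3, acetone, 50 °C
Reagents that add atoms: iodomethane, CI
Why: Williamson O-methylation of the only free phenol.

Step 12
Reactants: 27 benzyl 4,6-bis(benzyloxy)-3-[2-(ethoxycarbonyl)-5-methoxy-3-methylphenoxy]-2-[(2-pentyl-1,3-dioxolan-2-yl)methyl]benzoate; 3 N-methoxy-N-methylhexanamide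
Product: 29 benzyl 4,6-bis(benzyloxy)-3-[2-(ethoxycarbonyl)-5-methoxy-3-(2-oxoheptyl)phenoxy]-2-[(2-pentyl-1,3-dioxolan-2-yl)methyl]benzoate, via lithiated toluate 28 (not isolated)
Conditions: LiN(i-Pr)2 (1.5 equiv), THF, −78 °C; then 3, −78 → −40 °C; aq. NH4Cl
Reagents that add atoms: none
Why: Lateral lithiation and Weinreb acylation as in step 3; the ring B methyl is a primary, open benzylic site beside an ester, whereas the ring A methylene is secondary and shielded by the ketal and the ether oxygen, which should decide the site of deprotonation.

Step 13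
Reactants: 29 benzyl 4,6-bis(benzyloxy)-3-[2-(ethoxycarbonyl)-5-methoxy-3-(2-oxoheptyl)phenoxy]-2-[(2-pentyl-1,3-dioxolan-2-yl)methyl]benzoate
Product: 30 benzyl 4,6-bis(benzyloxy)-3-[2-carboxy-5-methoxy-3-(2-oxoheptyl)phenoxy]-2-[(2-pentyl-1,3-dioxolan-2-yl)methyl]benzoate
Conditions: LiOH, THF/H2O, rt → 40 °C; then dilute HCl to pH 3
Reagents that add atoms: lithium hydroxide, [Li+].[OH-]
Why: Saponification of the ring B ester helped by the neighbouring ketone (its enolate acylates on oxygen and hydroxide opens the lactone so formed), while the ring A benzyl ester, doubly ortho-substituted and without such help, should remain.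

Step 14
Reactants: 30 benzyl 4,6-bis(benzyloxy)-3-[2-carboxy-5-methoxy-3-(2-oxoheptyl)phenoxy]-2-[(2-pentyl-1,3-dioxolan-2-yl)methyl]benzoate
Product: 32 benzyl 4,6-bis(benzyloxy)-3-[(6-methoxy-1-oxo-3-pentyl-1H-isochromen-8-yl)oxy]-2-[(2-pentyl-1,3-dioxolan-2-yl)methyl]benzoate, via mixed anhydride 31 (not isolated)
Conditions: Ac2O, pyridine, DMAP (cat.), CH2Cl2, rt
Reagents that add atoms: none
Why: Enol lactonization of a 2-(2-oxoalkyl)benzoic acid through its mixed anhydride, the classical isocoumarin closure (the enol oxygen attacks the activated carboxyl in a 6-exo mode); the base-buffered medium keeps the dioxolane, so ring A cannot follow.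

Step 15
Reactants: 32 benzyl 4,6-bis(benzyloxy)-3-[(6-methoxy-1-oxo-3-pentyl-1H-isochromen-8-yl)oxy]-2-[(2-pentyl-1,3-dioxolan-2-yl)methyl]benzoate
Product: 33 benzyl 4,6-bis(benzyloxy)-3-[(6-methoxy-1-oxo-3-pentyl-1H-isochromen-8-yl)oxy]-2-(2-oxoheptyl)benzoate
Conditions: 1 M aq. HCl, THF, rt
Reagents that add atoms: water, O
Why: Acid-catalysed ketal hydrolysis; dilute aqueous acid at room temperature frees the ketone but cannot force lactonization onto the benzyl ester.

Step 16
Reactants: 33 benzyl 4,6-bis(benzyloxy)-3-[(6-methoxy-1-oxo-3-pentyl-1H-isochromen-8-yl)oxy]-2-(2-oxoheptyl)benzoate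
Product: 34 β-collatolic acid, 4,6-dihydroxy-3-[(6-methoxy-1-oxo-3-pentyl-1H-isochromen-8-yl)oxy]-2-(2-oxoheptyl)benzoic acid
Conditions: H2 (1 atm), 10% Pd/C, EtOAc, rt
Reagents that add atoms: none
Why: Hydrogenolysis of the benzyl ester and both benzyl ethers under neutral conditions, so the keto acid is released without acid or base; the reaction is to be stopped after three equivalents of hydrogen to spare the C3–C4 double bond of the isocoumarin.

## Compound list

1 | hexanoyl chloride | CCCCCC(=O)Cl | starting material
2 | N,O-dimethylhydroxylamine hydrochloride | CNOC.Cl | starting material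
3 | N-methoxy-N-methylhexanamide | CCCCCC(=O)N(C)OC | intermediate
4 | orsellinic acid (4,6-dihydroxy-2-methylbenzoic acid) | Cc1cc(O)cc(O)c1C(=O)O | starting material
5 | benzyl 4,6-bis(benzyloxy)-2-methylbenzoate | Cc1cc(OCc2ccccc2)cc(OCc2ccccc2)c1C(=O)OCc1ccccc1 | intermediate
6 | benzyl 4,6-bis(benzyloxy)-2-(lithiomethyl)benzoate (not isolated) | [Li]Cc1cc(OCc2ccccc2)cc(OCc2ccccc2)c1C(=O)OCc1ccccc1 | intermediate
7 | benzyl 4,6-bis(benzyloxy)-2-(2-oxoheptyl)benzoate | CCCCCC(=O)Cc1cc(OCc2ccccc2)cc(OCc2ccccc2)c1C(=O)OCc1ccccc1 | intermediate
8 | benzyl 4,6-bis(benzyloxy)-2-[(2-pentyl-1,3-dioxolan-2-yl)methyl]benzoate | CCCCCC1(Cc2cc(OCc3ccccc3)cc(OCc3ccccc3)c2C(=O)OCc2ccccc2)OCCO1 | intermediate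
9 | benzyl 4,6-bis(benzyloxy)-3-iodo-2-[(2-pentyl-1,3-dioxolan-2-yl)methyl]benzoate | CCCCCC1(Cc2c(I)c(OCc3ccccc3)cc(OCc3ccccc3)c2C(=O)OCc2ccccc2)OCCO1 | intermediate
10 | arylmagnesium chloride from 9, MgCl in place of iodine at C3 (not isolated) | CCCCCC1(Cc2c([Mg]Cl)c(OCc3ccccc3)cc(OCc3ccccc3)c2C(=O)OCc2ccccc2)OCCO1 | intermediate
11 | dimethyl arylboronate, B(OMe)2 at C3 (not isolated) | CCCCCC1(Cc2c(B(OC)OC)c(OCc3ccccc3)cc(OCc3ccccc3)c2C(=O)OCc2ccccc2)OCCO1 | intermediate
12 | benzyl 4,6-bis(benzyloxy)-3-hydroxy-2-[(2-pentyl-1,3-dioxolan-2-yl)methyl]benzoate | CCCCCC1(Cc2c(O)c(OCc3ccccc3)cc(OCc3ccccc3)c2C(=O)OCc2ccccc2)OCCO1 | intermediate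
13 | trichloroethylene | ClC=C(Cl)Cl | starting material
14 | benzyl 4,6-bis(benzyloxy)-3-{[(E)-1,2-dichloroethenyl]oxy}-2-[(2-pentyl-1,3-dioxolan-2-yl)methyl]benzoate | CCCCCC1(Cc2c(O/C(Cl)=C\Cl)c(OCc3ccccc3)cc(OCc3ccccc3)c2C(=O)OCc2ccccc2)OCCO1 | intermediate
15 | benzyl 4,6-bis(benzyloxy)-3-[(chloroethynyl)oxy]-2-[(2-pentyl-1,3-dioxolan-2-yl)methyl]benzoate (not isolated) | CCCCCC1(Cc2c(OC#CCl)c(OCc3ccccc3)cc(OCc3ccccc3)c2C(=O)OCc2ccccc2)OCCO1 | intermediate
16 | lithium alkynide of 17, Li on the terminal alkyne carbon (not isolated) | CCCCCC1(Cc2c(OC#C[Li])c(OCc3ccccc3)cc(OCc3ccccc3)c2C(=O)OCc2ccccc2)OCCO1 | intermediate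
17 | benzyl 4,6-bis(benzyloxy)-3-(ethynyloxy)-2-[(2-pentyl-1,3-dioxolan-2-yl)methyl]benzoate | CCCCCC1(Cc2c(OC#C)c(OCc3ccccc3)cc(OCc3ccccc3)c2C(=O)OCc2ccccc2)OCCO1 | intermediate
18 | ethyl diazoacetate | CCOC(=O)C=[N+]=[N-] | starting material
19 | methacrolein | CC(=C)C=O | starting material
20 | ethyl 2-diazo-3-hydroxy-4-methylpent-4-enoate (racemic, not isolated) | CCOC(=O)C(=[N+]=[N-])C(O)C(C)=C | intermediate
21 | ethyl 2-diazo-4-methyl-3-oxopent-4-enoate | CCOC(=O)C(=[N+]=[N-])C(=O)C(C)=C | intermediate
22 | ethyl 3-methyl-2-(oxomethylidene)but-3-enoate, the vinylketene (not isolated) | CCOC(=O)C(=C=O)C(C)=C | intermediate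
23 | ethyl 2-(aryloxy)-4-oxo-1-(prop-1-en-2-yl)cyclobut-2-ene-1-carboxylate, aryloxy = the ring A oxygen substituent of 17 (racemic, not isolated) | CCOC(=O)C1(C(C)=C)C(=O)C=C1Oc1c(CC2(CCCCC)OCCO2)c(C(=O)OCc2ccccc2)c(OCc2ccccc2)cc1OCc1ccccc1 | intermediate
24 | ethyl (2Z)-3-(aryloxy)-5-oxo-2-(prop-1-en-2-yl)penta-2,4-dienoate, the dienylketene (not isolated) | CCOC(=O)/C(C(C)=C)=C(/C=C=O)Oc1c(CC2(CCCCC)OCCO2)c(C(=O)OCc2ccccc2)c(OCc2ccccc2)cc1OCc1ccccc1 | intermediate
25 | ethyl 6-(aryloxy)-2-methyl-4-oxocyclohexa-1,5-diene-1-carboxylate (not isolated) | CCOC(=O)C1=C(C)CC(=O)C=C1Oc1c(CC2(CCCCC)OCCO2)c(C(=O)OCc2ccccc2)c(OCc2ccccc2)cc1OCc1ccccc1 | intermediate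
26 | benzyl 4,6-bis(benzyloxy)-3-[2-(ethoxycarbonyl)-5-hydroxy-3-methylphenoxy]-2-[(2-pentyl-1,3-dioxolan-2-yl)methyl]benzoate | CCCCCC1(Cc2c(Oc3cc(O)cc(C)c3C(=O)OCC)c(OCc3ccccc3)cc(OCc3ccccc3)c2C(=O)OCc2ccccc2)OCCO1 | intermediate
27 | benzyl 4,6-bis(benzyloxy)-3-[2-(ethoxycarbonyl)-5-methoxy-3-methylphenoxy]-2-[(2-pentyl-1,3-dioxolan-2-yl)methyl]benzoate | CCCCCC1(Cc2c(Oc3cc(OC)cc(C)c3C(=O)OCC)c(OCc3ccccc3)cc(OCc3ccccc3)c2C(=O)OCc2ccccc2)OCCO1 | intermediate
28 | ring B lithiomethyl derivative of 27 (not isolated) | CCCCCC1(Cc2c(Oc3cc(OC)cc(C[Li])c3C(=O)OCC)c(OCc3ccccc3)cc(OCc3ccccc3)c2C(=O)OCc2ccccc2)OCCO1 | intermediate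
29 | benzyl 4,6-bis(benzyloxy)-3-[2-(ethoxycarbonyl)-5-methoxy-3-(2-oxoheptyl)phenoxy]-2-[(2-pentyl-1,3-dioxolan-2-yl)methyl]benzoate | CCCCCC1(Cc2c(Oc3cc(OC)cc(CC(=O)CCCCC)c3C(=O)OCC)c(OCc3ccccc3)cc(OCc3ccccc3)c2C(=O)OCc2ccccc2)OCCO1 | intermediate
30 | benzyl 4,6-bis(benzyloxy)-3-[2-carboxy-5-methoxy-3-(2-oxoheptyl)phenoxy]-2-[(2-pentyl-1,3-dioxolan-2-yl)methyl]benzoate | CCCCCC1(Cc2c(Oc3cc(OC)cc(CC(=O)CCCCC)c3C(=O)O)c(OCc3ccccc3)cc(OCc3ccccc3)c2C(=O)OCc2ccccc2)OCCO1 | intermediate
31 | mixed acetic anhydride of 30 (not isolated) | CCCCCC1(Cc2c(Oc3cc(OC)cc(CC(=O)CCCCC)c3C(=O)OC(C)=O)c(OCc3ccccc3)cc(OCc3ccccc3)c2C(=O)OCc2ccccc2)OCCO1 | intermediate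
32 | benzyl 4,6-bis(benzyloxy)-3-[(6-methoxy-1-oxo-3-pentyl-1H-isochromen-8-yl)oxy]-2-[(2-pentyl-1,3-dioxolan-2-yl)methyl]benzoate | CCCCCC1(Cc2c(Oc3cc(OC)cc4cc(CCCCC)oc(=O)c34)c(OCc3ccccc3)cc(OCc3ccccc3)c2C(=O)OCc2ccccc2)OCCO1 | intermediate
33 | benzyl 4,6-bis(benzyloxy)-3-[(6-methoxy-1-oxo-3-pentyl-1H-isochromen-8-yl)oxy]-2-(2-oxoheptyl)benzoate | CCCCCC(=O)Cc1c(Oc2cc(OC)cc3cc(CCCCC)oc(=O)c23)c(OCc2ccccc2)cc(OCc2ccccc2)c1C(=O)OCc1ccccc1 | intermediate
34 | β-collatolic acid | CCCCCC(=O)Cc1c(Oc2cc(OC)cc3cc(CCCCC)oc(=O)c23)c(O)cc(O)c1C(=O)O | target

## Step count and risks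

Total step count: 16. Longest linear sequence: 14 steps (4 to 34 through steps 2–8 and 10–16); steps 1 and 9 are one-step side branches.

**Step 10 (key step, proposed new method).** The most likely failure is diversion of the ketene–alkyne adduct: closure through the ester carbonyl oxygen ([4+2], a pyranone) or through the alkenyl terminus, in place of [2+2] closure at carbon. The ester makes the ketene behave partly like an acylketene and stabilizes a dipolar intermediate. Further losses could come from carbene pathways other than the Wolff shift, polymerization of the ynol ether on heating, and acylation of the product phenol by excess ketene. Fallback (known chemistry): from phenol 12, Ullmann ether synthesis with ethyl 2-bromo-4-methoxy-6-methylbenzoate F1 (CuI, picolinic acid, K3PO4, DMSO, 90 °C) would give methyl ether 27 directly. The route is rejoined at step 12, and steps 7–11 fall away. F1 is a simple building block to be secured separately.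

**Step 8.** Butyllithium may add to the benzyl ester or metalate the benzylic methylene beside it before elimination and exchange are complete, and the aryl ethynyl ether may polymerize or hydrate during work-up. Fallback without alkyllithium: from phenol 12, O-vinylation (vinyl acetate, [Ir(cod)Cl]2, Na2CO3, toluene, 100 °C) to benzyl 4,6-bis(benzyloxy)-3-(ethenyloxy)-2-[(2-pentyl-1,3-dioxolan-2-yl)methyl]benzoate F2. Bromine addition at −78 °C then gives the 1,2-dibromoethyl ether F3, and double dehydrobromination with LiN(i-Pr)2 returns to 17.

**Step 5.** Iodination may lose regioselectivity, with attack at C5 because the bulky ketal side chain crowds C3, and the acid catalyst may partly remove the dioxolane. Fallback: iodinate earlier, where C3 is flanked only by a methyl group and no ketal is present. From 5, the same iodination gives benzyl 4,6-bis(benzyloxy)-3-iodo-2-methylbenzoate F4. Lateral lithiation and acylation with 3 give benzyl 4,6-bis(benzyloxy)-3-iodo-2-(2-oxoheptyl)benzoate F5, and ketalization as in step 4 returns to 9.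

**Step 12.** Deprotonation may occur at the wrong site (the ring A benzylic methylene beside its benzyl ester), or the lithiated toluate may condense with an ester group. Fallback: build the pyranone ring before the ether. From phenol 12, the copper-mediated ether synthesis described for step 10, now with 8-bromo-6-methoxy-3-pentyl-1H-isochromen-1-one F6, gives 32 directly, and the route is rejoined at step 15.

**Step 16.** Over-reduction of the isocoumarin C3–C4 double bond may set in before the hindered benzyl ether at C4 is fully cleaved. Fallback: non-reductive debenzylation of 33 with BCl3 and pentamethylbenzene in CH2Cl2 at −78 °C, which cleaves benzyl ethers and the benzyl ester and should leave the unchelated methyl ether. It leads from 33 straight to 34, and no compound outside the route is made (entry F0).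

## Further compounds

F1 | step 10 | ethyl 2-bromo-4-methoxy-6-methylbenzoate | CCOC(=O)c1c(C)cc(OC)cc1Br
F2 | step 8 | benzyl 4,6-bis(benzyloxy)-3-(ethenyloxy)-2-[(2-pentyl-1,3-dioxolan-2-yl)methyl]benzoate | CCCCCC1(Cc2c(OC=C)c(OCc3ccccc3)cc(OCc3ccccc3)c2C(=O)OCc2ccccc2)OCCO1
F3 | step 8 | benzyl 4,6-bis(benzyloxy)-3-(1,2-dibromoethoxy)-2-[(2-pentyl-1,3-dioxolan-2-yl)methyl]benzoate (racemic) | CCCCCC1(Cc2c(OC(Br)CBr)c(OCc3ccccc3)cc(OCc3ccccc3)c2C(=O)OCc2ccccc2)OCCO1
F4 | step 5 | benzyl 4,6-bis(benzyloxy)-3-iodo-2-methylbenzoate | Cc1c(I)c(OCc2ccccc2)cc(OCc2ccccc2)c1C(=O)OCc1ccccc1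
F5 | step 5 | benzyl 4,6-bis(benzyloxy)-3-iodo-2-(2-oxoheptyl)benzoate | CCCCCC(=O)Cc1c(I)c(OCc2ccccc2)cc(OCc2ccccc2)c1C(=O)OCc1ccccc1
F6 | step 12 | 8-bromo-6-methoxy-3-pentyl-1H-isochromen-1-one | CCCCCc1cc2cc(OC)cc(Br)c2c(=O)o1
F0 | step 16 | none | none
A1 | alternative 1 | 3-[(6-methoxy-1-oxo-3-pentyl-1H-isochromen-8-yl)oxy]-5-(2-pentyl-1,3-dioxolan-2-yl)pent-3-en-2-one | CC(=O)C(Oc1cc(OC)cc2cc(CCCCC)oc(=O)c12)=CCC1(CCCCC)OCCO1
A2 | alternative 1 | dibenzyl malonate | O=C(CC(=O)OCc1ccccc1)OCc1ccccc1
A3 | alternative 1 | benzyl 2-hydroxy-5-[(6-methoxy-1-oxo-3-pentyl-1H-isochromen-8-yl)oxy]-4-oxo-6-[(2-pentyl-1,3-dioxolan-2-yl)methyl]cyclohex-1-ene-1-carboxylate (5,6-trans, racemic) | O=C(OCc1ccccc1)C1=C(O)CC(=O)[C@@H](Oc2cc(OC)cc3cc(CCCCC)oc(=O)c23)[C@@H]1CC1(CCCCC)OCCO1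
A4 | alternative 2 | 8-{[4-methoxy-2,4-bis(trimethylsilyloxy)buta-1,3-dien-1-yl]oxy}-6-methoxy-3-pentyl-1H-isochromen-1-one | COC(O[Si](C)(C)C)=CC(O[Si](C)(C)C)=COc1cc(OC)cc2cc(CCCCC)oc(=O)c12
A5 | alternative 2 | benzyl 4-(2-pentyl-1,3-dioxolan-2-yl)but-2-ynoate | O=C(OCc1ccccc1)C#CCC1(CCCCC)OCCO1
A6 | alternative 2 | benzyl 4,6-dihydroxy-3-[(6-methoxy-1-oxo-3-pentyl-1H-isochromen-8-yl)oxy]-2-[(2-pentyl-1,3-dioxolan-2-yl)methyl]benzoate | O=C(OCc1ccccc1)c1c(O)cc(O)c(Oc2cc(OC)cc3cc(CCCCC)oc(=O)c23)c1CC1(CCCCC)OCCO1
A7 | alternative 3 | benzyl 4,6-bis(benzyloxy)-3-[5-methoxy-2-(trifluoromethanesulfonyloxy)-3-(trimethylsilyl)phenoxy]-2-[(2-pentyl-1,3-dioxolan-2-yl)methyl]benzoate | COc1cc(Oc2c(CC3(CCCCC)OCCO3)c(C(=O)OCc3ccccc3)c(OCc3ccccc3)cc2OCc2ccccc2)c(OS(=O)(=O)C(F)(F)F)c([Si](C)(C)C)c1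
A8 | alternative 3 | dimethyl malonate | COC(=O)CC(=O)OC
A9 | alternative 3 | benzyl 4,6-bis(benzyloxy)-3-[5-methoxy-2-(methoxycarbonyl)-3-(2-methoxy-2-oxoethyl)phenoxy]-2-[(2-pentyl-1,3-dioxolan-2-yl)methyl]benzoate | CCCCCC1(Cc2c(Oc3cc(OC)cc(CC(=O)OC)c3C(=O)OC)c(OCc3ccccc3)cc(OCc3ccccc3)c2C(=O)OCc2ccccc2)OCCO1
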